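**Retrosynthetic overview**
- The furanone is closed last, the way the ring is thought to arise in the alga: an electrophilic halogen (haloperoxidase-type I+) attacks an open-chain brominated C9 acid and triggers lactonization. The acid is used as its 4-yne (the dehydrated form of the biogenetic 4-oxo acid), so one anti 5-exo-dig iodolactonization forms the ring, installs iodine and fixes the (E)-CHI geometry.
- The (carboxylate-cis-to-ethynyl) 3-bromo-en-ynoate comes from hydroxide opening and desilylation of an (E)-α-(bromoalkylidene)-β-lactone in the same flask.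
- The β-lactone comes from an (R)-silyl-diynol by Pd(II) anti-bromopalladation/cyclocarbonylation, which adds Br and the carboxyl carbon across the proximal alkyne.
- The (R)-diynol comes from asymmetric transfer hydrogenation of a diynone, made by acylating bis-TMS-butadiyne with butanoyl chloride.
- Ring order: transient β-lactone (step 3), then the furanone (step 4).

Assumption: the SMILES is read as the (1R)-carbinol and the (5E)-iodomethylene isomer (I trans to the ring oxygen, cis to C-4); in the fallback to step 2 the ligand enantiomer that gives the (R)-carbinol is meant.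

**Route**

Step 1
Reactants: 1 1,4-bis(trimethylsilyl)buta-1,3-diyne; 2 butanoyl chloride
Product: 3 8-(trimethylsilyl)octa-5,7-diyn-4-one
Conditions: AlCl3 (1.05 equiv), CH2Cl2, 0 °C
Reagents that add atoms: none
Why: Desilylative (ipso) Friedel–Crafts-type acylation of an alkynylsilane: the acylium ion attacks the silyl-bearing alkyne carbon (β-silyl cation), Me3SiCl is lost, and the deactivated ynone is not acylated a second time.

Step 2
Reactants: 3 8-(trimethylsilyl)octa-5,7-diyn-4-one
Product: 4 (4R)-8-(trimethylsilyl)octa-5,7-diyn-4-ol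
Conditions: Ru[(R,R)-TsDPEN](p-cymene) (16-electron amido complex, 1 mol %), i-PrOH, 25 °C
Reagents that add atoms: none
Why: Noyori–Ikariya asymmetric transfer hydrogenation of an α,β-alkynyl ketone; the (R,R)-catalyst delivers hydride to the face that gives the (R)-propargylic alcohol (alkynyl in the role of the aryl group), which sets the only stereocentre without reducing the C≡C bonds.

Step 3
Reactants: 4 (4R)-8-(trimethylsilyl)octa-5,7-diyn-4-ol
Product: 5 (3E,4R)-3-[1-bromo-3-(trimethylsilyl)prop-2-yn-1-ylidene]-4-propyloxetan-2-one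
Conditions: PdBr2 (5 mol %), CuBr2 (3 equiv), LiBr (5 equiv), CO (1 atm), MeCN, 0 °C to rt
Reagents that add atoms: carbon monoxide, [C-]#[O+]; copper(II) bromide, Br[Cu]Br (bromide pool shared with LiBr, [Li+].[Br-])
Why: Proposed new method: bromide-saturated Pd(II) binds the hydroxyl-flanked C5≡C6 alkyne and external Br− attacks C-6 anti to Pd (trans-halopalladation, the mode established for Pd(II) with excess LiX), CO inserts into the C-5 vinyl–Pd bond and the neighbouring OH closes the β-lactone with Br trans and the alkynyl group cis to the carbonyl while CuBr2 reoxidises Pd(0); the closest known reaction type is the PdX2/CuX2 halo-cyclocarbonylation of 2-alkynols to α-(haloalkylidene)-β-lactones, and the halide-rich polar medium is chosen to enforce external anti attack over syn insertion; the carbinol C–O bond is untouched, so (R) is retained.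

Step 4
Reactants: 5 (3E,4R)-3-[1-bromo-3-(trimethylsilyl)prop-2-yn-1-ylidene]-4-propyloxetan-2-one
Product: 8 (5E)-4-bromo-3-[(1R)-1-hydroxybutyl]-5-(iodomethylene)furan-2(5H)-one, via silylated lithium enynoate 6 (not isolated), via lithium enynoate 7 (not isolated)
Conditions: LiOH (2.2 equiv), THF/H2O, 0 °C to rt; then AcOH to pH 8, NaHCO3, I2 (1.3 equiv), MeCN, 0 °C, dark
Reagents that add atoms: lithium hydroxide, [Li+].[OH-]; iodine, II
Why: Hydroxide opens the strained β-lactone at the acyl carbon (retention at the carbinol) and cleaves the C(sp)–Si bond, and the carboxylate, held cis to the ethynyl group, then undergoes a haloperoxidase-like iodolactonization in which it adds 5-exo-dig, anti to the iodonium, at the internal alkyne carbon, closing the furanone and setting the exocyclic (E)-CHI geometry in one event.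

**Compound list**

1 | 1,4-bis(trimethylsilyl)buta-1,3-diyne | C[Si](C)(C)C#CC#C[Si](C)(C)C | starting material
2 | butanoyl chloride | CCCC(Cl)=O | starting material
3 | 8-(trimethylsilyl)octa-5,7-diyn-4-one | CCCC(=O)C#CC#C[Si](C)(C)C | intermediate
4 | (4R)-8-(trimethylsilyl)octa-5,7-diyn-4-ol | CCC[C@@H](O)C#CC#C[Si](C)(C)C | intermediate
5 | (3E,4R)-3-[1-bromo-3-(trimethylsilyl)prop-2-yn-1-ylidene]-4-propyloxetan-2-one (Br cis to C-4, alkynyl cis to C=O) | CCC[C@@H]1/C(=C(\Br)C#C[Si](C)(C)C)C(=O)O1 | intermediate
6 | lithium (2E)-3-bromo-2-[(1R)-1-hydroxybutyl]-5-(trimethylsilyl)pent-2-en-4-ynoate (carboxylate cis to alkynyl) | CCC[C@@H](O)/C(C(=O)[O-])=C(\Br)C#C[Si](C)(C)C.[Li+] | intermediate (not isolated)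
7 | lithium (2E)-3-bromo-2-[(1R)-1-hydroxybutyl]pent-2-en-4-ynoate (carboxylate cis to ethynyl) | CCC[C@@H](O)/C(C(=O)[O-])=C(\Br)C#C.[Li+] | intermediate (not isolated)
8 | (5E)-4-bromo-3-[(1R)-1-hydroxybutyl]-5-(iodomethylene)furan-2(5H)-one | CCC[C@@H](O)C1=C(Br)/C(=C\I)OC1=O | target

**Step count and risks**

Total steps: 4. Longest linear sequence: 4 (1/2 → 3 → 4 → 5 → 8).

Most likely to fail, in order:

Step 3. The bromopalladation may go syn and give the (Z)-lactone, which cannot close onto the alkyne. CuBr2/Br− may also attack the silyl diyne or open the β-lactone. The fallback sets out from 4. A magnesium-alkoxide-directed anti-carbomagnesiation with vinylmagnesium chloride (vinyl to C-5, Mg chelated at C-6; THF/cyclohexane, heat) followed by an NBS quench gives (4R,5Z)-6-bromo-5-ethenyl-8-(trimethylsilyl)oct-5-en-7-yn-4-ol F1. Lemieux–Johnson cleavage of the vinyl group (OsO4 cat., NaIO4, 2,6-lutidine) gives (2E)-3-bromo-2-[(1R)-1-hydroxybutyl]-5-(trimethylsilyl)pent-2-en-4-ynal F2. Pinnick oxidation (NaClO2, NaH2PO4, 2-methyl-2-butene) gives (2E)-3-bromo-2-[(1R)-1-hydroxybutyl]-5-(trimethylsilyl)pent-2-en-4-ynoic acid F3. Its lithium salt (LiOH) is 6, where the route is rejoined.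

Step 4. Possible failures are 6-endo closure to a 5-iodopyran-2-one, iodination of the alkyne C–H, and E-to-Z drift of the crowded iodoalkene under I2 and light. The fallback sets out from 7. Stoichiometric anti-oxymercuration (Hg(OAc)2, then NaCl), which is reliably 5-exo for alkynoic acids, gives chloro{(E)-[3-bromo-4-((1R)-1-hydroxybutyl)-5-oxofuran-2(5H)-ylidene]methyl}mercury F4. Iododemercuration with I2 (retention) comes back at 8.

Step 2. The ee may be lower with a linear alkyl diynone, and the ynone is base-sensitive. The fallback sets out from 1. Mono-desilylation with MeLi·LiBr and an aqueous quench gives 4-(trimethylsilyl)buta-1,3-diyne F5. Catalytic asymmetric alkynylation of butanal with F5 (Zn–ProPhenol, Me2Zn, Ph3P=O, toluene, 4 °C) comes back at 4 and by-passes 3.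

**Further compounds**

F1 | step 3 | (4R,5Z)-6-bromo-5-ethenyl-8-(trimethylsilyl)oct-5-en-7-yn-4-ol | CCC[C@@H](O)/C(C=C)=C(\Br)C#C[Si](C)(C)C
F2 | step 3 | (2E)-3-bromo-2-[(1R)-1-hydroxybutyl]-5-(trimethylsilyl)pent-2-en-4-ynal | CCC[C@@H](O)/C(C=O)=C(\Br)C#C[Si](C)(C)C
F3 | step 3 | (2E)-3-bromo-2-[(1R)-1-hydroxybutyl]-5-(trimethylsilyl)pent-2-en-4-ynoic acid | CCC[C@@H](O)/C(C(=O)O)=C(\Br)C#C[Si](C)(C)C
F4 | step 4 | chloro{(E)-[3-bromo-4-((1R)-1-hydroxybutyl)-5-oxofuran-2(5H)-ylidene]methyl}mercury | CCC[C@@H](O)C1=C(Br)/C(=C\[Hg]Cl)OC1=O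
F5 | step 2 | 4-(trimethylsilyl)buta-1,3-diyne | C#CC#C[Si](C)(C)C
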